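The highest target reading in the amber run stood at 1.70 times that in the violet run, each as a fraction of its own charge, while amber's reagent charge was 2.00 times violet's. From that ratio I had to choose the next flask.

| flask | starting material | reagent | second substrate | temperature | remark | time |
|---|---|---|---|---|---|---|
| violet | 0.034 M | 0.075 M | 0.025 M | −25 °C | run made earlier |  |
| red | 0.075 M | 0.075 M | 0.025 M | −5 °C | run made earlier |  |
| amber | 0.050 M | 0.15 M | 0.025 M | −25 °C | run made earlier |  |
| elm | 0.050 M | 0.0750 M | 0.0250 M | 10 °C |  | 10 min |
| birch | 0.050 M | 0.0750 M | 0.0250 M | −5 °C |  | 10 min |
| ash | 0.050 M | 0.0750 M | 0.0250 M | −20 °C |  | 10 min |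

| run | time / min | target / % |
|---|---|---|
| violet | 2.00 | 10.0 |
| violet | 6.00 | 17.7 |
| violet | 8.00 | 20.4 |
| violet | 15.0 | 22.9 |
| violet | 25.0 | 23.0 |
| violet | 30.0 | 22.4 |
| red | 1.00 | 13.3 |
| red | 1.33 | 14.6 |
| red | 2.00 | 16.1 |
| red | 3.00 | 16.3 |
| red | 5.00 | 15.6 |
| red | 8.00 | 13.6 |
| red | 12.0 | 12.4 |
| amber | 3.00 | 24.1 |
| amber | 8.00 | 36.1 |
| amber | 15.0 | 39.1 |
| amber | 25.0 | 37.2 |
| amber | 30.0 | 35.5 |

(standard deviation of a reading: 0.3 percentage points)

- the earlier runs were read with a standard deviation of 0.3 percentage points
- steps under discussion: target <-> isomer of the product; starting material + reagent -> target; starting material <-> dormant form; 2 second substrate -> self-condensation product; starting material + second substrate -> cross product; second substrate + reagent -> second product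

- the best flask by amount of target, in percent of the starting material charged; "all alike" if 1.5 percentage points covers them all (elm / birch / ash / all alike)
- amount of target at the end, in percent of the starting material charged, elm
- amount of target at the end, in percent of the starting material charged, birch
- amount of target at the end, in percent of the starting material charged, ash

1. The gain was smaller than the rise in reagent, so I let reagent compete with a loss that does not use it. I wrote the fraction of the charge reaching target or its isomer as reagent/(reagent + K), with K a reagent level of my own, and took each highest reading as that fraction.

2. Target draws reagent, so I used the mean of the charge and the charge less that draw. Violet gave K = 0.238 M and amber gave 0.218 M, so I took 0.228 M.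

3. The red run, read the same way, gave 0.354 M, larger than the cold value. So I chose ash, at −20 °C, which stands beside the cold runs.

4. For ash the charge gave a first answer of 0.247. Putting that back, mean reagent stood at 0.918 of its charge, and the second round gave 0.232. I carried this as the capture share, a share of the whole charge, and reagent became the charge to change next.

5. The forecast said ash, with 10% for elm, 13% for birch and 21% for ash, on the ground that “reagent competes with a roughly first-order loss”. Its ash figure counts target, while my share counts target and isomer together.

The flasks gave 16.1% in elm, 13.9% in birch and 20.4% in ash, so the best was ash.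

    target ⇌ isomer of the product (K = 10.0, k = 7.30 × 10⁻⁴ /s, Ea = 80.0 kJ/mol, ΔH = −20.0 kJ/mol)
    starting material + reagent → target (k = 0.0240 /M/s, Ea = 47.0 kJ/mol)
    starting material ⇌ dormant form (K = 2.60, k = 0.00350 /s, Ea = 67.0 kJ/mol, ΔH = −38.0 kJ/mol)
    2 second substrate → self-condensation product (k = 0.0230 /M/s, Ea = 36.0 kJ/mol)
    starting material + second substrate → cross product (k = 0.100 /M/s, Ea = 56.0 kJ/mol)
    second substrate + reagent → second product (k = 0.0950 /M/s, Ea = 43.0 kJ/mol)
    (constants at −20 °C)

At the start of ash, the forward step to dormant form alone used starting material at 1.9 times the rate of the step to target, and after 10.0 min dormant form stood at 42.1% against 20.4% of target. Target and isomer together then held 27.4% against my capture share of 0.232, with 57.2% still standing as starting material and dormant form.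

In a neighbour like ash but with 0.30 M of reagent, the same two rounds give a share of 0.568, then 0.556, which is 2.40 times ash's and scales ash's target to 48.9%. That flask gave 50.1%.

(Readings and results stem from a simulated flask with made-up constants; noise was put on by code.)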